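**Retrosynthetic overview**

1. Target 27 ⇐ enal 26: the cyclohexenone is closed last through C13–C14 by intramolecular hydroacylation of the (Z)-enal C–H across the C14=C15 ring alkene of a preformed oxepene; the syn H/acyl addition sets C14 and C15.
2. Enabling feature: the formyl carbon C13 of the (Z)-C11=C12 enal on C10 lies 1,6 to C14 of the oxepene alkene, C1 and C10 are cis on the tetrahydrofuran, and H-15 and C13 are syn on the oxepane ring.
3. 26 ⇐ oxonene by RCM at C6=C7 ⇐ C4 by chelate-controlled allylation ⇐ (Z)-enoate by cuprate addition to a C10 ynoate ⇐ oxepene by O3–C16 etherification after Still–Gennari olefination at C14.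
4. C3 by chelate-controlled dithiane addition to a C2 acetyl group; the THF core (C1, C2, C9, C10) comes from the desymmetrised furan–maleic anhydride adduct, its two arms being differentiated by ROM/RCM through a methallyl ester and a Pd/formate allylic transposition.
5. Ring order: tetrahydrofuran → oxepene → oxonene → cyclohexenone.

Key step: step 22

Locants C1–C17 follow eunicellane numbering of the target: C2/C9 flank the THF oxygen, C1/C10 are the ring-fusion carbons, C3 carries the tertiary ether, C4 the butanoate, C6=C7 is the ring alkene, C11=C12–C13(=O) the enone, and C14–C15–C16 the oxepane branch.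

Assumption: quinine is taken to deliver hemiester 2 in the absolute sense drawn; if induction in this exo-oxa series is opposite, the pseudo-enantiomeric quinidine is used instead.

**Route**

Step 1
Reactants: 1 exo-7-oxabicyclo[2.2.1]hept-5-ene-2,3-dicarboxylic anhydride
Product: 2 (1S,2R,3S,4R)-3-exo-(methoxycarbonyl)-7-oxabicyclo[2.2.1]hept-5-ene-2-exo-carboxylic acid
Conditions: quinine (1.1 equiv), MeOH (3 equiv), toluene/CCl4, −55 °C; alkaloid recovered by acid wash
Reagents that add atoms: methanol, CO
Why: Cinchona-alkaloid-mediated desymmetrising methanolysis of a meso anhydride should open one enantiotopic carbonyl, fixing the absolute configuration of the four future THF centres (C1, C2, C9, C10) and leaving the acid on the future C10.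

Step 2
Reactants: 2 hemiester
Product: 3 methyl 2-methylallyl exo,exo-7-oxabicyclo[2.2.1]hept-5-ene-2,3-dicarboxylate (methallyl ester on future C10)
Conditions: K2CO3, 3-bromo-2-methylprop-1-ene, DMF, 0 °C to rt
Reagents that add atoms: 3-bromo-2-methylprop-1-ene, C=C(C)CBr
Why: Carboxylate O-alkylation with an allylic bromide should install the tether that will deliver C7 and its methyl group to the arm next to C10 only.

Step 3
Reactants: 3 methyl methallyl diester
Product: 5 THF-fused seven-membered allylic lactone (C11(=O)–O–C6H2–C7(Me)=C8H) carrying the C2 vinyl group and the C14 methyl ester, via ring-opened divinyl diester 4 (not isolated)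
Conditions: second-generation Grubbs catalyst (5 mol %), ethene (1 atm), CH2Cl2, rt; then Ar sparge, toluene, 80 °C, 2 mM
Reagents that add atoms: ethene, C=C
Why: Strain-driven ring-opening metathesis followed by ring-closing metathesis (ring-rearrangement metathesis) should close only the trans-fused seven-membered lactone onto the adjacent arm, since the ester on C10 cannot reach the far vinyl group, so the two THF arms become different.

Step 4
Reactants: 5 allylic lactone
Product: 6 acid with 2-methylallyl on C9, vinyl on C2, CO2H on C10 and CO2Me on C1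
Conditions: Pd(OAc)2 (5 mol %), n-Bu3P (20 mol %), HCO2H, Et3N, THF, reflux; acidic work-up
Reagents that add atoms: none
Why: Pd-catalysed formate hydrogenolysis of the allylic C6–O bond (Tsuji–Trost-type) should deliver hydride to the more substituted allyl terminus C8, giving the 1,1-disubstituted terminal alkene and freeing the C11 acid.

Step 5
Reactants: 6 acid ester
Product: 8 cis-fused γ-lactone (C14H2–O–C11(=O)) carrying C9 methallyl and C2 vinyl, via hydroxy acid 7 (not isolated)
Conditions: LiBEt3H (3.2 equiv), THF, −78 to 0 °C; then 1 M HCl, rt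
Reagents that add atoms: none
Why: Hydride reduction of the methyl ester in the presence of the inert lithium carboxylate, then acid-induced lactonisation of the cis γ-hydroxy acid, should differentiate C14 (alcohol level) from C11 (acid level) and lock C1/C10 cis.

Step 6
Reactants: 8 vinyl lactone
Product: 9 C2 acetyl (methyl ketone) lactone
Conditions: PdCl2 (10 mol %), CuCl, O2 (1 atm), DMF/H2O 7:1, rt
Reagents that add atoms: water, O
Why: Wacker oxidation should convert the monosubstituted vinyl group to the methyl ketone (C3 and its methyl), leaving the 1,1-disubstituted methallyl alkene untouched.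

Step 7
Reactants: 9 methyl ketone
Product: 10 tertiary alcohol bearing a 1,3-dithian-2-yl group on C3
Conditions: 9 precomplexed with MgBr2·OEt2, CH2Cl2/THF, −78 °C; 2-lithio-1,3-dithiane (from 1,3-dithiane, n-BuLi, THF, −30 °C); NH4Cl quench
Reagents that add atoms: 1,3-dithiane, C1CSCSC1
Why: Cram-chelate addition of a Corey–Seebach formyl-anion equivalent to the α-alkoxy ketone should set C3, the metal bridging ketone O and THF O so that the nucleophile enters anti to C1, and the ketone should react before the lactone at −78 °C.

Step 8
Reactants: 10 dithiane lactone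
Product: 11 lactol (C11 hemiacetal, anomer mixture)
Conditions: DIBAL-H (2.5 equiv), CH2Cl2, −78 °C; Rochelle salt
Reagents that add atoms: none
Why: Low-temperature DIBAL-H reduction of a γ-lactone should stop at the lactol, which masks the epimerisable C11 aldehyde in a cis-fused ring.

Step 9
Reactants: 11 lactol
Product: 12 alkyne (C10–C≡CH) with free C14 primary and C3 tertiary hydroxyl groups
Conditions: dimethyl (1-diazo-2-oxopropyl)phosphonate, K2CO3, MeOH, 0 °C to rt
Reagents that add atoms: dimethyl (1-diazo-2-oxopropyl)phosphonate, CC(=O)C(=[N+]=[N-])P(=O)(OC)OC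
Why: Ohira–Bestmann (Seyferth–Gilbert) homologation of the ring-opened hydroxy aldehyde should give the terminal alkyne (C11–C12) and release the C14 alcohol.

Step 10
Reactants: 12 alkynyl diol
Product: 13 C14 aldehyde
Conditions: (COCl)2, DMSO, CH2Cl2, −78 °C; Et3N, −78 to −20 °C
Reagents that add atoms: none
Why: Swern oxidation should oxidise only the primary alcohol; the tertiary alcohol, dithiane and alkyne are inert, and the low temperature limits epimerisation at C1.

Step 11
Reactants: 13 aldehyde
Product: 14 methyl (Z)-2-methyl-2-enoate (C14=C15(Me)–C16O2Me, C1 cis to the ester)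
Conditions: methyl 2-[bis(2,2,2-trifluoroethoxy)phosphoryl]propanoate, KHMDS, 18-crown-6, THF, −78 °C
Reagents that add atoms: methyl 2-[bis(2,2,2-trifluoroethoxy)phosphoryl]propanoate, COC(=O)C(C)P(=O)(OCC(F)(F)F)OCC(F)(F)F
Why: Still–Gennari olefination should give the Z-trisubstituted enoate under kinetic control, placing C16 cis to C1 as the oxepene requires.

Step 12
Reactants: 14 Z-enoate
Product: 15 Z-allylic alcohol (C16 primary OH, C3 tertiary OH)
Conditions: DIBAL-H (4 equiv), CH2Cl2, −78 °C; Rochelle salt
Reagents that add atoms: none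
Why: 1,2-Reduction of the enoate by DIBAL-H should give the allylic alcohol without touching alkyne, dithiane or alkene geometry.

Step 13
Reactants: 15 diol
Product: 17 oxepene (ring O3–C16–C15(Me)=C14–C1–C2–C3) trans-fused to the THF, via allylic mesylate 16 (not isolated)
Conditions: MsCl (1.05 equiv), Et3N, CH2Cl2, −40 °C; then NaH, THF, 0 °C to rt, high dilution
Reagents that add atoms: none
Why: Selective sulfonylation of the primary allylic alcohol followed by intramolecular Williamson etherification (7-exo-tet) by the tertiary alkoxide should close the oxepene, the Z alkene holding C16 next to O3 and the SN2' mode being excluded by the strained trans-fused five-membered ring it would give.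

Step 14
Reactants: 17 alkynyl oxepene
Product: 19 methyl ynoate (C10–C≡C–CO2Me), via lithium acetylide 18 (not isolated)
Conditions: n-BuLi (1.05 equiv), THF, −78 °C; ClCO2Me, −78 to 0 °C
Reagents that add atoms: methyl chloroformate, COC(=O)Cl
Why: Deprotonation of the terminal alkyne (far more acidic than the hindered dithiane C–H) and C-acylation with a chloroformate should add C13.

Step 15
Reactants: 19 ynoate
Product: 20 methyl (Z)-3-methyl-2-enoate (C10 cis to CO2Me)
Conditions: Me2CuLi (from MeLi, CuI), THF, −78 °C; quench at −78 °C with MeOH then NH4Cl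
Reagents that add atoms: lithium dimethylcuprate, [Li+].C[Cu-]C
Why: syn-Carbocupration of the ynoate and cold protonation should give the Z-β-methyl enoate with C10 and C13 cis, the geometry needed for the later ring closure.

Step 16
Reactants: 20 dithiane
Product: 21 C4 aldehyde (α-alkoxy, α-quaternary)
Conditions: MeI, CaCO3, MeCN/H2O 9:1, 45 °C
Reagents that add atoms: water, O
Why: Alkylative hydrolysis of the dithiane (S-methylation, then hydrolysis) should unmask the aldehyde under conditions that spare alkenes and the enoate.

Step 17
Reactants: 21 aldehyde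
Product: 22 homoallylic alcohol (C4–OH, C5H2–C6H=CH2)
Conditions: allyltributylstannane, MgBr2·OEt2, CH2Cl2, −78 to −20 °C
Reagents that add atoms: allyltributylstannane, C=CC[Sn](CCCC)(CCCC)CCCC
Why: Chelation-controlled (Keck-type) allylation should set C4, Mg bridging the aldehyde O and the oxepene ether O so that the allyl group enters from the methyl side of C3, away from C2.

Step 18
Reactants: 22 diene
Product: 23 oxonene tricycle (THF/oxepene/oxonene) with Z-C6=C7, C4–OH and the Z-enoate
Conditions: second-generation Grubbs catalyst (10 mol %), CH2Cl2, 1 mM, reflux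
Reagents that add atoms: none
Why: Ring-closing metathesis of the allyl and methallyl arms held cis on the THF should close the nine-membered ring, which can only accommodate the Z trisubstituted alkene; the other trisubstituted and electron-poor alkenes are inert.

Step 19
Reactants: 23 hydroxy enoate
Product: 24 diol (C4–OH and Z-allylic C13–OH)
Conditions: DIBAL-H (3.5 equiv), CH2Cl2, −78 °C; Rochelle salt
Reagents that add atoms: none
Why: DIBAL-H 1,2-reduction of the only ester present should give the Z-allylic alcohol with the geometry retained.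

Step 20
Reactants: 24 diol
Product: 25 (Z)-enal with free C4–OH
Conditions: TEMPO (10 mol %), PhI(OAc)2 (1.1 equiv), CH2Cl2, rt
Reagents that add atoms: none
Why: Oxoammonium (TEMPO) oxidation should select the primary allylic alcohol over the hindered secondary C4–OH and should not isomerise the Z alkene.

Step 21
Reactants: 25 hydroxy enal
Product: 26 (Z)-enal C4 butanoate
Conditions: butanoic anhydride, Et3N, DMAP (cat.), CH2Cl2, 0 °C to rt
Reagents that add atoms: butanoic anhydride, CCCC(=O)OC(=O)CCC
Why: DMAP-catalysed acylation of the secondary alcohol should install the butanoate; the β,β-disubstituted enal is a poor Michael acceptor and should keep its geometry.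

Step 22
Reactants: 26 (Z)-enal butanoate
Product: 27 target (CNP0271677.1)
Conditions: [Rh(dppe)]ClO4 (10 mol %, from [Rh(nbd)(dppe)]ClO4 and H2, then Ar purge), 1,2-dichloroethane, 60–80 °C
Reagents that add atoms: none
Why: Proposed new method: Rh(I) inserts into the formyl C–H of the (Z)-enal to give an acyl–Rh(III) hydride that the Z C11=C12 bond and the cis C1/C10 substituents hold against the C14=C15 bond of the oxepene; syn hydrometalation (H to C15, Rh to the less substituted C14) gives a seven-membered acyl(alkyl)rhodacycle and C–C reductive elimination forms C13–C14. The closest known reaction type is the Rh(I)- or Ni(0)-catalysed intramolecular alkene hydroacylation (4-pentenals to cyclopentanones, 2-(but-3-enyl)benzaldehydes to tetralones by exo closure), which has not been shown for an enal C–H adding across a trisubstituted cyclic allyl ether. The cyclohexenone closes in the 6-exo-trig mode. C14 is controlled by the C1 stereocentre, because the tether from C10 can reach only the alkene face syn to C10 (cis ring fusion), and C15 is controlled by the stereospecific syn addition of acyl and hydride across the ring alkene, which places H-15 cis to C13 and the methyl group trans, as in the target. The step needs hydroacylation to win over decarbonylation and alkene isomerisation (a cationic chelating-diphosphine Rh centre and the enforced proximity of the alkene serve this), 6-exo over 7-endo closure (Rh prefers the secondary C14 to the tertiary C15) and retention of the Z enal (neutral, non-nucleophilic medium); the C6=C7 alkene is out of reach and the butanoate is inert.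

**Compound list**

1 | exo-7-oxabicyclo[2.2.1]hept-5-ene-2,3-dicarboxylic anhydride (meso) | C1[C@@H]2O[C@H](C=1)[C@@H](C(=O)O3)[C@H]2C3=O | starting material
2 | (1S,2R,3S,4R)-3-exo-(methoxycarbonyl)-7-oxabicyclo[2.2.1]hept-5-ene-2-exo-carboxylic acid | C1[C@@H]2O[C@H](C=1)[C@@H](C(=O)OC)[C@H]2C(=O)O | intermediate
3 | methyl 2-methylallyl exo,exo-7-oxabicyclo[2.2.1]hept-5-ene-2,3-dicarboxylate | C1[C@@H]2O[C@H](C=1)[C@@H](C(=O)OC)[C@H]2C(=O)OCC(C)=C | intermediate
4 | 2,5-cis-divinyl-THF 3,4-cis-diester (methyl ester on C1, methallyl ester on C10) | C=C[C@@H]1O[C@H](C=C)[C@@H](C(=O)OC)[C@H]1C(=O)OCC(C)=C | intermediate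
5 | THF trans-fused seven-membered allylic lactone with C2 vinyl and C1 CO2Me | C1[C@@H]2O[C@H](C=C)[C@@H](C(=O)OC)[C@H]2C(=O)OCC(C)=1 | intermediate
6 | C9-(2-methylallyl), C2-vinyl THF with CO2H on C10 and CO2Me on C1 | C=C(C)C[C@@H]1O[C@H](C=C)[C@@H](C(=O)OC)[C@H]1C(=O)O | intermediate
7 | hydroxy acid (C14H2OH on C1, CO2H on C10) | C=C(C)C[C@@H]1O[C@H](C=C)[C@@H](CO)[C@H]1C(=O)O | intermediate
8 | cis-fused γ-lactone (C14H2–O–C11(=O)) with C9 methallyl and C2 vinyl | C=C(C)C[C@@H]1O[C@H](C=C)[C@@H](CO2)[C@H]1C2=O | intermediate
9 | C2-acetyl lactone | C=C(C)C[C@@H]1O[C@H](C(C)=O)[C@@H](CO2)[C@H]1C2=O | intermediate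
10 | C3 tertiary alcohol with 1,3-dithian-2-yl (C4), lactone | C=C(C)C[C@@H]1O[C@H]([C@@](O)(C3SCCCS3)C)[C@@H](CO2)[C@H]1C2=O | intermediate
11 | lactol of 10 | C=C(C)C[C@@H]1O[C@H]([C@@](O)(C3SCCCS3)C)[C@@H](CO2)[C@H]1C2O | intermediate
12 | C10 ethynyl, C1 hydroxymethyl, C3 tertiary alcohol | C=C(C)C[C@@H]1O[C@H]([C@@](O)(C2SCCCS2)C)[C@@H](CO)[C@H]1C#C | intermediate
13 | C14 aldehyde | C=C(C)C[C@@H]1O[C@H]([C@@](O)(C2SCCCS2)C)[C@@H](C=O)[C@H]1C#C | intermediate
14 | methyl (Z)-2-methyl-2-enoate at C1 | C=C(C)C[C@@H]1O[C@H]([C@@](O)(C2SCCCS2)C)[C@@H](/C=C(/C)C(=O)OC)[C@H]1C#C | intermediate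
15 | Z-allylic alcohol (C16–OH), C3–OH | C=C(C)C[C@@H]1O[C@H]([C@@](O)(C2SCCCS2)C)[C@@H](/C=C(/C)CO)[C@H]1C#C | intermediate
16 | C16 allylic mesylate | C=C(C)C[C@@H]1O[C@H]([C@@](O)(C2SCCCS2)C)[C@@H](/C=C(/C)COS(C)(=O)=O)[C@H]1C#C | intermediate
17 | THF-fused oxepene with C10 ethynyl and C3 dithianyl | C=C(C)C[C@@H]1O[C@H]([C@@]3(C2SCCCS2)C)[C@@H](C=C(C)CO3)[C@H]1C#C | intermediate
18 | lithium acetylide of 17 | C=C(C)C[C@@H]1O[C@H]([C@@]3(C2SCCCS2)C)[C@@H](C=C(C)CO3)[C@H]1C#[C-].[Li+] | intermediate
19 | methyl ynoate | C=C(C)C[C@@H]1O[C@H]([C@@]3(C2SCCCS2)C)[C@@H](C=C(C)CO3)[C@H]1C#CC(=O)OC | intermediate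
20 | methyl (Z)-3-methyl-2-enoate at C10, dithiane | C=C(C)C[C@@H]1O[C@H]([C@@]3(C2SCCCS2)C)[C@@H](C=C(C)CO3)[C@H]1/C(C)=C\C(=O)OC | intermediate
21 | C4 aldehyde | C=C(C)C[C@@H]1O[C@H]([C@@]3(C=O)C)[C@@H](C=C(C)CO3)[C@H]1/C(C)=C\C(=O)OC | intermediate
22 | C4 homoallylic alcohol | C=C(C)C[C@@H]1O[C@H]([C@@]3([C@H](O)CC=C)C)[C@@H](C=C(C)CO3)[C@H]1/C(C)=C\C(=O)OC | intermediate
23 | THF/oxepene/oxonene tricycle, C4–OH, (Z)-enoate | O[C@@H]1C/C=C(/C)C[C@@H]2O[C@H]3[C@H]([C@H]2/C(C)=C\C(=O)OC)C=C(C)CO[C@@]13C | intermediate
24 | tricyclic diol (C4–OH, C13–OH) | O[C@@H]1C/C=C(/C)C[C@@H]2O[C@H]3[C@H]([C@H]2/C(C)=C\CO)C=C(C)CO[C@@]13C | intermediate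
25 | tricyclic (Z)-enal, C4–OH | O[C@@H]1C/C=C(/C)C[C@@H]2O[C@H]3[C@H]([C@H]2/C(C)=C\C=O)C=C(C)CO[C@@]13C | intermediate
26 | tricyclic (Z)-enal C4 butanoate | CCCC(=O)O[C@@H]1C/C=C(/C)C[C@@H]2O[C@H]3[C@H]([C@H]2/C(C)=C\C=O)C=C(C)CO[C@@]13C | intermediate
27 | CNP0271677.1, (1R,2S,3S,4R,6Z,9S,10S,14R,15R) in eunicellane numbering | CCCC(=O)O[C@@H]1C/C=C(/C)C[C@@H]2O[C@H]3[C@@H]4[C@H]2C(C)=CC(=O)[C@@H]4[C@@H](C)CO[C@@]13C | target

**Step count and risk**

Total step count: 22. Longest linear sequence: 22 steps (fully linear from 1).

Steps most likely to fail: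

Step 22 (proposed new method). After C–H oxidative addition, decarbonylation of the acyl-rhodium hydride and Rh–H-mediated alkene isomerisation may outrun insertion of the hindered trisubstituted alkene. The fallback uses known chemistry and sets out from 26. A Me2AlCl-promoted type-I intramolecular carbonyl–ene reaction (CH2Cl2, −78 °C), as in the cyclisation of (Z)-3-methyl-2-enals onto trisubstituted alkenes, should form C13–C14 on the same alkene face and give the C13 allylic alcohol with an exocyclic C15 methylene F1. Hydroxyl-directed hydrogenation with a cationic Rh(I) diphosphine catalyst ([Rh(nbd)(dppb)]BF4, H2, stopped after one equivalent) should deliver hydrogen to C15 from the side of the C13–O bond, cis to C13, and give the saturated allylic alcohol F2. Dess–Martin oxidation of F2 then returns to the route at 27. The weak point of this fallback is competing directed reduction of the C11=C12 allylic alkene.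

Step 3. Oligomerisation by ring-opening metathesis may outrun closure of the ruthenium alkylidene onto the 1,1-disubstituted alkene of an ester that must adopt its s-cis form. The fallback is a relay ring-rearrangement metathesis and sets out from 2. Hex-5-enal and ethyl 2-(triphenylphosphoranylidene)propanoate should give ethyl (2E)-2-methylocta-2,7-dienoate F3, and DIBAL-H reduction should give (2E)-2-methylocta-2,7-dien-1-ol F4. Carbodiimide esterification of 2 with F4 gives the relay diester F5. With the second-generation Grubbs catalyst under ethene, ruthenium loads on the terminal alkene of F5, expels cyclopentene and is delivered directly onto the hindered carbon, which then opens the strained alkene intramolecularly. This comes back to the route at 5.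

Step 13. Intermolecular alkylation and E2 or chloride-exchange loss of the allylic sulfonate may outrun the 7-exo closure by the hindered tertiary alkoxide. The fallback changes the bond-forming event from SN2 to lactol reduction and sets out from 14. DIBAL-H (2.2 equiv, −78 °C) should reduce the ester to the Z-enal, which is trapped by the C3 hydroxyl as the seven-membered allylic lactol F6. Ionic reduction of F6 (Et3SiH, BF3·OEt2, CH2Cl2, −78 °C) through the conjugated oxocarbenium ion should give the cyclic ether and come back to the route at 17.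

**Further compounds**

F1 | step 22 | tetracyclic C13 allylic alcohol with exocyclic C15 methylene (carbonyl–ene product) | CCCC(=O)O[C@@H]1C/C=C(/C)C[C@@H]2O[C@H]3[C@@H]4[C@H]2C(C)=CC(O)[C@@H]4C(=C)CO[C@@]13C
F2 | step 22 | tetracyclic C13 allylic alcohol with saturated C15 (13-dihydro target) | CCCC(=O)O[C@@H]1C/C=C(/C)C[C@@H]2O[C@H]3[C@@H]4[C@H]2C(C)=CC(O)[C@@H]4[C@@H](C)CO[C@@]13C
F3 | step 3 | ethyl (2E)-2-methylocta-2,7-dienoate | CCOC(=O)/C(C)=C/CCCC=C
F4 | step 3 | (2E)-2-methylocta-2,7-dien-1-ol | OC/C(C)=C/CCCC=C
F5 | step 3 | relay diester of 2 (methyl ester on future C1, (2E)-2-methylocta-2,7-dienyl ester on future C10) | C1[C@@H]2O[C@H](C=1)[C@@H](C(=O)OC)[C@H]2C(=O)OC/C(C)=C/CCCC=C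
F6 | step 13 | seven-membered allylic lactol (C16 hemiacetal) of the oxepene | C=C(C)C[C@@H]1O[C@H]([C@@]3(C2SCCCS2)C)[C@@H](C=C(C)C(O)O3)[C@H]1C#C
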